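(The earlier runs and the new flask are simulated for an exercise, and the scatter is random.)

Of the starting material charged at 0.10 M, the south run, with 0.069 M of protic impurity, reads 65.6% as target after 40.0 min, with 13.2% of starting material unreacted. The west run, with 0.18 M of impurity, reads less target, 63.4%, although its reading of starting material is lower too, 12.1%.

in all of them: starting material 0.10 M

| charge | protic impurity | remark | time |
|---|---|---|---|
| south | 0.069 M | run made earlier |  |
| north-east | 0.096 M | run made earlier |  |
| west | 0.18 M | run made earlier |  |
| Thursday's | 0.0600 M |  | 40 min |
| Saturday's | 0.100 M |  | 40 min |
| Monday's | 0.150 M |  | 40 min |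

- south (time / min: target / %, starting material / %): 8.00: 24.7, 66.9; 15.0: 40.8, 47.3; 25.0: 54.5, 28.2; 30.0: 59.1, 22.3; 40.0: 65.6, 13.2
- north-east (time / min: target / %, starting material / %): 3.00: 10.9, 85.8; 6.00: 20.7, 74.5; 12.0: 33.5, 55.2; 20.0: 46.9, 36.6; 40.0: 64.2, 12.7
- west (time / min: target / %, starting material / %): 8.00: 25.0, 66.3; 15.0: 39.7, 46.9; 25.0: 53.4, 26.0; 30.0: 57.7, 20.9; 40.0: 63.4, 12.1

(each reading ± 0.5 percentage points)

- "hardly changes" means that all values lie within two and a half points (for a concentration: within two and a half percent of the largest)

* amount of target at the end, in percent of the starting material charged for Thursday's, Saturday's, Monday's, in this order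
* how that number moves from the first to the last of them (falls, then rises / rises all the way / rises, then falls / hardly changes / falls all the way)

These two runs are taken as the ends of the range and joined by a straight line. The drop of 2.2 percentage points in target over 0.111 M of impurity gives 0.198 L mol⁻¹, the impurity price, which is the fraction of the charge lost from the target at 40 min per mole per litre of added impurity. It is a reading resting on two values that each scatter by 0.5 points.

Thursday's flask is the close neighbour of the south run, with the same charge of starting material and the same time, and it holds 0.00900 M less impurity, just outside the joined range. It should end beside the south run because the price makes that difference worth 0.18 points, less than the scatter. My reckoning therefore puts Thursday's at 65.8%, Saturday's at 65.0% and Monday's at 64.0%. The span of 1.8 points stays inside the margin of 2.5 points.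

The forecast, slightly different from this reckoning, gave 66%, 64.7% and 63.8%, a row that hardly changes, on the ground that “All three new runs lie roughly within the tested range”.

The flasks give 65.5%, 64.9% and 64.2%, so the amount of target hardly changes.

    starting material → target (k = 6.30 × 10⁻⁴ s⁻¹)
    starting material + intermediate B → side product (k = 0.00640 L mol⁻¹ s⁻¹)
    starting material → intermediate A (k = 1.70 × 10⁻⁴ s⁻¹)
    starting material + protic impurity → quenched substrate (k = 2.80 × 10⁻⁴ L mol⁻¹ s⁻¹)
    intermediate A ⇌ intermediate B (K = 1.60, k = 0.00120 s⁻¹)

At 40.0 min Thursday's flask holds 1.72% of quenched substrate and Monday's flask 4.22%, and 97% of Monday's protic impurity is still there, unbound, so in that flask the impurity stands nearly constant, the pseudo-first-order case for the quenching step. Carried from Saturday's 64.9% to Monday's impurity, the price gives 63.9%, against the 64.2% found. Carried to the north-east run, which holds 0.00400 M less impurity than Saturday's, it gives 65.0%, where the reading at 40.0 min stands at 64.2%.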